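**Retrosynthetic overview**
1. Target 6 consists of two identical 3-bromo-4,5-dihydroxybenzyl halves joined through the central ArCH2–CH2Ar bond. Both benzene rings are bought intact, so no ring is formed in the route.
2. Last disconnection: the four O–Me bonds of tetramethyl ether 4 (BBr3).
3. Key disconnection: the central CH2–CH2 bond of 4, formed from two molecules of benzyl bromide 3 by cathodic reductive radical homocoupling at a silver cathode (electrochemical Wurtz dimerisation).
4. Enabling feature: each bridge CH2 is benzylic, with the ring C4 oxygen para to it. The sp3 C–Br bond is therefore reduced well before the ring C3–Br bond, and the two benzyl radicals are identical, so coupling can only give the symmetric bibenzyl.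
5. Bromide 3 comes in two steps (NaBH4, then PBr3) from commercial 3-bromo-4,5-dimethoxybenzaldehyde 1, which already carries the Br/O/O pattern of each ring.

Key step: step 3

Remark on the chemistry: the target has no stereocentre, stereogenic axis or stereogenic double bond. It is achiral, so no stereocontrol is required anywhere in the route.

**Step 1**
Reactants: 1 3-bromo-4,5-dimethoxybenzaldehyde
Product: 2 (3-bromo-4,5-dimethoxyphenyl)methanol
Conditions: NaBH4, MeOH, 0 °C to rt; H2O work-up
Reagents that add atoms: none
Why: Borohydride reduction of an aryl aldehyde to the benzylic alcohol is chemoselective and leaves the aryl bromide and methyl ethers untouched.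

**Step 2**
Reactants: 2 (3-bromo-4,5-dimethoxyphenyl)methanol
Product: 3 1-bromo-5-(bromomethyl)-2,3-dimethoxybenzene (3-bromo-4,5-dimethoxybenzyl bromide)
Conditions: PBr3 (0.4 equiv), CH2Cl2, 0 °C; used promptly after a short silica plug
Reagents that add atoms: phosphorus tribromide, BrP(Br)Br
Why: Activation of the benzylic alcohol as a phosphite ester followed by SN2 displacement by bromide is the standard conversion of benzylic alcohols into benzylic bromides and should be fast for this para-alkoxy-activated position.

**Step 3**
Reactants: 3 1-bromo-5-(bromomethyl)-2,3-dimethoxybenzene (two molecules)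
Product: 4 1,2-bis(3-bromo-4,5-dimethoxyphenyl)ethane
Conditions: divided H-cell, Ag-foil cathode, Mg anode, 0.1 M Et4NBF4, dry MeCN, controlled potential on the first (benzylic C–Br) wave located by cyclic voltammetry, ca. 1 F/mol, rt, Ar
Reagents that add atoms: none
Why: Dissociative one-electron reduction of the benzylic C–Br bond of 3 at the halophilic silver surface should release bromide and a 3-bromo-4,5-dimethoxybenzyl radical, and two such radicals combine at their CH2 termini to form the central CH2–CH2 bond. The closest known reaction type is the cathodic reductive homocoupling of benzyl bromides to bibenzyls at silver cathodes in acetonitrile. No ring is closed and no stereocentre is created, since 4 is achiral. The step needs chemoselectivity for the sp3 C–Br bond over the ring C–Br bond and for radical coupling over two-electron reduction to the toluene; the first is secured because the weak benzylic C–Br bond is expected to be reduced roughly 1 V before the aryl C–Br bond, so a potential held on the first wave should leave both ring bromines intact. The second is secured by the dry aprotic medium free of acidic protons (the phenols are masked as methyl ethers) and a high substrate concentration, under which any benzyl anion that does form is alkylated by a second molecule of 3 to give the same product 4. Because the two halves are identical, no cross-selectivity is required.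

**Step 4**
Reactants: 4 1,2-bis(3-bromo-4,5-dimethoxyphenyl)ethane
Product: 6 1,2-bis(3-bromo-4,5-dihydroxyphenyl)ethane, via bis(B-bromodioxaborole) ester 5 (not isolated)
Conditions: BBr3 (6 equiv), CH2Cl2, −78 °C to rt; then degassed ice-water, EtOAc extraction under Ar
Reagents that add atoms: none
Why: Lewis-acid ether cleavage with BBr3 (bromide attacks the O-methyl carbon of the aryl ether–borane complex) is the standard unmasking of bromocatechols, spares the aryl bromides and the ethane bridge, and the cyclic bromoborate 5 is hydrolysed to the free catechols on aqueous work-up.

**Compound list**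
1 | 3-bromo-4,5-dimethoxybenzaldehyde (5-bromoveratraldehyde) | COc1cc(C=O)cc(Br)c1OC | starting material
2 | (3-bromo-4,5-dimethoxyphenyl)methanol | COc1cc(CO)cc(Br)c1OC | intermediate
3 | 1-bromo-5-(bromomethyl)-2,3-dimethoxybenzene (3-bromo-4,5-dimethoxybenzyl bromide) | COc1cc(CBr)cc(Br)c1OC | intermediate
4 | 1,2-bis(3-bromo-4,5-dimethoxyphenyl)ethane | COc1cc(CCc2cc(OC)c(OC)c(Br)c2)cc(Br)c1OC | intermediate
5 | 1,2-bis(2,4-dibromo-1,3,2-benzodioxaborol-6-yl)ethane (bis(B-bromodioxaborole) ester, formed in the flask, not isolated) | BrB1Oc2cc(CCc3cc(Br)c4OB(Br)Oc4c3)cc(Br)c2O1 | intermediate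
6 | 1,2-bis(3-bromo-4,5-dihydroxyphenyl)ethane | Oc1cc(CCc2cc(O)c(O)c(Br)c2)cc(Br)c1O | target

**Total step count:** 4
**Longest linear sequence:** 4 steps (1 → 2 → 3 → 4 → 6; both halves of the key step come from the same sequence)

**Steps most likely to fail**

1. Step 3. The benzyl radical may take up a second electron and be protonated by adventitious water or by acetonitrile, giving hydrodebromination at the benzylic position. Drift of the cathode potential or fouling of the silver surface could also start cleavage of the ring C–Br bonds. The fallback forms the same bridge by olefination at the alkene oxidation level and sets out from compound 3. Heating 3 with PPh3 in toluene should give (3-bromo-4,5-dimethoxybenzyl)triphenylphosphonium bromide F1. Its ylide (LiHMDS, THF, −78 °C to rt) should undergo a Wittig reaction with aldehyde 1 to give mainly (Z)-1,2-bis(3-bromo-4,5-dimethoxyphenyl)ethene F2, accompanied by its E isomer (F3, described under the next fallback). Diimide reduction of the isomer mixture (TsNHNH2, NaOAc, DME/H2O, reflux) saturates the double bond without hydrogenolysis of the aryl bromides. The fallback returns to the route at compound 4.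

2. Step 2. The para-alkoxy-activated benzylic bromide may ionise during isolation, leading to Friedel–Crafts self-alkylation, ether formation or hydrolysis on silica. The fallback avoids any benzylic halide and sets out from compound 1. McMurry coupling of 1 (TiCl4, Zn, THF, reflux; aryl bromides are tolerated) should give (E)-1,2-bis(3-bromo-4,5-dimethoxyphenyl)ethene F3. Diimide reduction as above then gives the bibenzyl, and the fallback returns to the route at compound 4.

3. Step 4. Cleavage of the methoxy groups flanked by bromine may stop at partially methylated phenols, and the electron-rich bis-catechol may be oxidised to o-quinones by air during the quench and purification. The fallback moves the demethylation to the robust aldehyde stage and carries acid-labile acetals instead; it sets out from compound 1.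
   - BBr3 in CH2Cl2 should convert 1 into 3-bromo-4,5-dihydroxybenzaldehyde F4, an electron-poor, oxidation-resistant catechol that tolerates forcing conditions.
   - MOMCl and iPr2NEt in CH2Cl2 should give 3-bromo-4,5-bis(methoxymethoxy)benzaldehyde F5.
   - NaBH4 in MeOH should give [3-bromo-4,5-bis(methoxymethoxy)phenyl]methanol F6.
   - Neutral Appel bromination (CBr4, PPh3, CH2Cl2, 0 °C) should give 1-bromo-5-(bromomethyl)-2,3-bis(methoxymethoxy)benzene F7.
   - The silver-cathode homocoupling of step 3 should give 1,2-bis[3-bromo-4,5-bis(methoxymethoxy)phenyl]ethane F8.
   - Degassed HCl in MeOH at rt to 40 °C removes the four MOM groups under non-oxidising acidic conditions, and the fallback returns to the route at compound 6.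

**Further compounds**
F1 | step 3 | (3-bromo-4,5-dimethoxybenzyl)triphenylphosphonium bromide | COc1cc(C[P+](c2ccccc2)(c2ccccc2)c2ccccc2)cc(Br)c1OC.[Br-]
F2 | step 3 | (Z)-1,2-bis(3-bromo-4,5-dimethoxyphenyl)ethene | COc1cc(/C=C\c2cc(OC)c(OC)c(Br)c2)cc(Br)c1OC
F3 | step 2 | (E)-1,2-bis(3-bromo-4,5-dimethoxyphenyl)ethene | COc1cc(/C=C/c2cc(OC)c(OC)c(Br)c2)cc(Br)c1OC
F4 | step 4 | 3-bromo-4,5-dihydroxybenzaldehyde | O=Cc1cc(O)c(O)c(Br)c1
F5 | step 4 | 3-bromo-4,5-bis(methoxymethoxy)benzaldehyde | COCOc1cc(C=O)cc(Br)c1OCOC
F6 | step 4 | [3-bromo-4,5-bis(methoxymethoxy)phenyl]methanol | COCOc1cc(CO)cc(Br)c1OCOC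
F7 | step 4 | 1-bromo-5-(bromomethyl)-2,3-bis(methoxymethoxy)benzene | COCOc1cc(CBr)cc(Br)c1OCOC
F8 | step 4 | 1,2-bis[3-bromo-4,5-bis(methoxymethoxy)phenyl]ethane | COCOc1cc(CCc2cc(OCOC)c(OCOC)c(Br)c2)cc(Br)c1OCOC
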